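(The numbers of this flask come from no measurement, and the outcome is calculated.)

I started from the easy step: X goes over to E with a half-life of 14.3 h, counting that step by itself, while pairs of X also leave as X2. E then passes reversibly into J and into Q.

| flask | X | remark | time |
|---|---|---|---|
| eta | 0.30 M | a single well-mixed tank run continuously and read at steady state, 100 h in it on average |  |
| alpha | 0.30 M | a single well-mixed tank run continuously and read at steady state, 10 h in it on average |  |
| epsilon | 0.30 M | a closed flask charged with all of it at once and left for 10 h | 10 h |

* order of the set-ups by the share of J in all that became J or Q, at the outlet or at the end, highest first (eta / alpha / epsilon)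
* share of J in all that became J or Q, at the outlet or at the end, eta
* share of J in all that became J or Q, at the outlet or at the end, alpha
* share of J in all that became J or Q, at the outlet or at the end, epsilon

- percentages count the X that a species holds: one X2 counts as two
- a step written with two of one species runs at k times the square of its concentration and takes two of it each time
- the stated concentrations are those of everything mixed, before any reaction; amounts are the same in each set-up
- run time (epsilon): 10 h

    X → E (k1 = 8.1 × 10⁻⁴ /min)
    E ⇌ J (K2 = 0.36, k2 = 0.032 /min)
    E ⇌ Q (K3 = 33, k3 = 0.0019 /min)
    2 X → X2 (k4 = 0.013 /M/min)

E forms J faster than it forms Q, yet equilibrium favours Q, the pattern of kinetic against thermodynamic control. So I asked how long each product stays once formed. A J waits on average 11.2 min before going back to E, which is the equilibrium constant over the forward rate constant, and I called this its return lifetime. The same reckoning gave Q 289 h.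

In a tank a product also leaves with the outflow, so I added the two loss rates and inverted the sum to get a holding time. The steady amount of a product is then its forward rate constant, times E, times its holding time. E cancels in the ratio of J to Q, so I needed no figure for X or for its loss to X2.

In tank alpha, with 10 h on average, J was held 11.0 min and Q 9.67 h. That gave a ratio of J to Q of 0.321 and a share of 24.3 %. In tank eta, with 100 h on average, J was held 11.2 min, but Q was held 74.3 h, longer than in alpha. The ratio fell to 0.0424 and the share to 4.07 %. Closed flask epsilon has no outflow, so my holding time did not apply there, and my own reckoning stopped short of a figure for that flask.

The forecast gave the order epsilon > alpha > eta, with 4.07 % for eta, 24.3 % for alpha and 27.8 % for epsilon, on the ground that “J equilibrates quickly with E, while the nearly irreversible Q keeps accumulating”.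

The simulation gave epsilon > alpha > eta, with 4.07 % in eta, 24.3 % in alpha and 28.0 % in epsilon, so both tanks stood where I had reckoned them.

The main reason for the low share in tank eta was the reverse step, J to E: with that step taken away, the share rose from 4.07 % to 95.8 %. The average stay in eta spanned 536 return lifetimes, so J had ample time to go back to E and on to Q. In closed flask epsilon, the 10 h spanned 53.6 return lifetimes, and striking the same step lifted the share from 28.0 % to 94.5 %.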